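**Plan**

- Cuts: the sulfate O–S bond on ring A C4 and the group masking N4 are handled last. The 24-membered ring is opened at the N4–CH2 bond of the four-carbon arm. Behind that lie the two amide C–N bonds, the two cinnamoyl C=C bonds and the ring A C3–O–ring B aryl ether bond.
- Enabling feature: N4 is the only amine nitrogen of the macrocycle. It sits between the (CH2)3 arm leading to the ring B amide N1 and the (CH2)4 arm leading to the ring A amide N8. Carried as a 2-nitrobenzenesulfonamide (Ns) N–H it is masked, yet acidic enough to be alkylated by the terminal CH2OH of the four-carbon arm.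
- Forward: ring A (3,4-dihydroxybenzaldehyde, O4 as MOM ether) is olefinated, joined to ring B by SNAr on 4-fluorobenzaldehyde and olefinated again. The ring B acid is amidated with mono-Ns 1,3-diaminopropane, then the ring A acid with 4-aminobutanol.
- The macrocycle is the only ring made. It closes by Mitsunobu N-alkylation, which also completes the spermidine chain. MOM cleavage, O-sulfation and Ns removal finish the route.
- There is no stereocentre. The two E alkenes come from a stabilised-ylide Wittig reaction and a Knoevenagel–Doebner condensation and are not touched afterwards.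

Key step: step 9

Assumption: aryl sulfates are drawn as the hydrogen sulfate and N4 as the free amine, as in the target SMILES. In practice 19 would be handled as its pyridinium salt, and 20 would be isolated as the inner salt (N4 protonated by the sulfate), which is the same compound.

Step 1
Reactants: 1 3,4-dihydroxybenzaldehyde
Product: 2 3-hydroxy-4-(methoxymethoxy)benzaldehyde
Conditions: MOMCl (1.05 equiv), K2CO3 (1.1 equiv), acetone, 0 °C to rt, N2
Reagents that add atoms: chloromethyl methyl ether, COCCl
Why: The 4-OH is conjugated with the para formyl group and is the more acidic phenol, so one equivalent of weak base should form mainly its phenoxide and the Williamson-type O-alkylation should fall on O4, a selectivity well established for this aldehyde.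

Step 2
Reactants: 2 3-hydroxy-4-(methoxymethoxy)benzaldehyde
Product: 3 methyl (E)-3-[3-hydroxy-4-(methoxymethoxy)phenyl]prop-2-enoate
Conditions: Ph3P=CHCO2Me, toluene, 80 °C
Reagents that add atoms: methyl (triphenylphosphoranylidene)acetate, COC(=O)C=P(c1ccccc1)(c1ccccc1)c1ccccc1
Why: The Wittig reaction of an ester-stabilised ylide with an aromatic aldehyde is reliably E-selective and tolerates a free phenol and the MOM acetal.

Step 3
Reactants: 3 methyl (E)-3-[3-hydroxy-4-(methoxymethoxy)phenyl]prop-2-enoate; 4 4-fluorobenzaldehyde
Product: 5 methyl (E)-3-[3-(4-formylphenoxy)-4-(methoxymethoxy)phenyl]prop-2-enoate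
Conditions: K2CO3, dry DMF, 100 °C
Reagents that add atoms: none
Why: In this nucleophilic aromatic substitution (SNAr) the para formyl group activates the C–F bond towards the phenoxide of 3, while the ester, alkene and MOM ether are inert to dry carbonate.

Step 4
Reactants: 5 methyl (E)-3-[3-(4-formylphenoxy)-4-(methoxymethoxy)phenyl]prop-2-enoate
Product: 7 (E)-3-[4-[5-[(E)-3-methoxy-3-oxoprop-1-enyl]-2-(methoxymethoxy)phenoxy]phenyl]prop-2-enoic acid (ring B acid; ring A methyl ester), via arylidenemalonic acid 6 (not isolated)
Conditions: malonic acid, pyridine, piperidine (cat.), 85 °C; work-up at pH 4, 0 °C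
Reagents that add atoms: malonic acid, OC(=O)CC(=O)O
Why: The Knoevenagel–Doebner condensation and decarboxylation should deliver the E acid directly, so the two acrylic termini are differentiated (free acid against methyl ester) without a deprotection, and the pyridine-buffered medium spares the MOM acetal.

Step 5
Reactants: 8 1,3-diaminopropane
Product: 9 N-(3-aminopropyl)-2-nitrobenzenesulfonamide
Conditions: NsCl (1 equiv) added slowly to 8 (6 equiv), CH2Cl2, 0 °C to rt
Reagents that add atoms: 2-nitrobenzenesulfonyl chloride, O=S(=O)(Cl)c1ccccc1[N+](=O)[O-]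
Why: Sulfonylation of a large excess of the symmetrical diamine statistically favours the monosulfonamide, and the surplus diamine binds the acid and washes out with water.

Step 6
Reactants: 7 ring B acid with ring A methyl ester; 9 N-(3-aminopropyl)-2-nitrobenzenesulfonamide
Product: 11 methyl (E)-3-[4-(methoxymethoxy)-3-[4-[(E)-3-[3-(2-nitrobenzenesulfonamido)propylamino]-3-oxoprop-1-enyl]phenoxy]phenyl]prop-2-enoate, via ring B benzotriazolyl ester 10 (not isolated)
Conditions: EDC, HOBt, DMF, 0 °C to rt
Reagents that add atoms: none
Why: In this carbodiimide/HOBt amide coupling the primary amine of 9 is far more nucleophilic than its sulfonamide N–H, so only the N1 amide should form.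

Step 7
Reactants: 11 ring B amide with ring A methyl ester
Product: 12 (E)-3-[4-(methoxymethoxy)-3-[4-[(E)-3-[3-(2-nitrobenzenesulfonamido)propylamino]-3-oxoprop-1-enyl]phenoxy]phenyl]prop-2-enoic acid
Conditions: LiOH, THF/MeOH/H2O, rt; then 1 M HCl to pH 4, 0 °C
Reagents that add atoms: lithium hydroxide, [Li+].[OH-]
Why: Ester saponification at room temperature leaves the secondary amide, the (deprotonated) sulfonamide and the base-stable MOM ether intact, and the brief cold acidification is too mild to open the acetal.

Step 8
Reactants: 12 ring A acid; 13 4-aminobutan-1-ol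
Product: 15 seco hydroxy sulfonamide (E)-N-(4-hydroxybutyl)-3-[4-(methoxymethoxy)-3-[4-[(E)-3-[3-(2-nitrobenzenesulfonamido)propylamino]-3-oxoprop-1-enyl]phenoxy]phenyl]prop-2-enamide, via ring A benzotriazolyl ester 14 (not isolated)
Conditions: EDC, HOBt, DMF, 0 °C to rt
Reagents that add atoms: none
Why: In this carbodiimide/HOBt amide coupling the amine of the amino alcohol outruns its hydroxyl for the active ester, so the alcohol needs no protecting group.

Step 9
Reactants: 15 seco hydroxy sulfonamide
Product: 17 N4-(2-nitrobenzenesulfonyl) macrocycle bearing the ring A O4 methoxymethyl ether (24-membered; both alkenes E), via alkoxyphosphonium sulfonamidate zwitterion 16 (not isolated)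
Conditions: PPh3 (3 equiv), DIAD (3 equiv), THF/toluene, rt; 15 in THF added by syringe pump over 12 h (final ca. 1 mM)
Reagents that add atoms: none
Why: PPh3 and DIAD combine to a betaine that takes the acidic N–H proton of the 2-nitrobenzenesulfonamide and passes its phosphonium centre to the primary hydroxyl, so 15 becomes zwitterion 16, which holds nucleophile and leaving group in one molecule. The sulfonamide anion then displaces Ph3P=O from the terminal CH2 of the four-carbon arm in an SN2 step, which forms the N4–CH2 bond, completes the spermidine chain and closes the 24-membered ring end to end (24-exo-tet, the departing oxygen outside the ring). The reaction type is the Fukuyama–Mitsunobu alkylation of 2-nitrobenzenesulfonamides, established both for intermolecular polyamine assembly and for closing medium and large azacycles. No stereocentre is created, and the two E alkenes, the MOM acetal and the diaryl ether are spectators under these neutral conditions. Site selectivity rests on acidity: only the sulfonamide is deprotonated by the betaine, the two secondary amide N–H groups are far too weakly acidic, and because the hydroxyl lies four carbons from its amide nitrogen, carbonyl-oxygen participation would need a seven-membered imidate instead of an easy five- or six-membered one. Ring closure is favoured over oligomerisation by slow addition into a dilute reagent solution, and the flat E-cinnamoyl/diaryl ether half of the chain limits the number of rotors that must be frozen.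

Step 10
Reactants: 17 N4-Ns macrocycle MOM ether
Product: 18 N4-Ns macrocycle with free ring A C4 phenol
Conditions: HCl (1.25 M in MeOH), MeOH/THF, 40 °C
Reagents that add atoms: none
Why: Acid-catalysed acetal exchange with methanol cleaves the aryl MOM ether under conditions that leave the cinnamamides, the diaryl ether and the tertiary sulfonamide untouched.

Step 11
Reactants: 18 N4-Ns macrocycle phenol
Product: 19 N4-Ns macrocycle ring A C4 hydrogen sulfate
Conditions: SO3·pyridine (5 equiv), pyridine, rt to 40 °C; Sephadex LH-20 or C18
Reagents that add atoms: sulfur trioxide–pyridine complex, [O-]S(=O)(=O)[n+]1ccccc1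
Why: In this O-sulfation with an amine–SO3 complex the phenol is the only competent nucleophile, because N4 is a tertiary sulfonamide and secondary amides are not sulfonated under these conditions.

Step 12
Reactants: 19 N4-Ns macrocycle hydrogen sulfate
Product: 20 target CID124202369 (isolated as the inner salt)
Conditions: PhSH, K2CO3, DMF, rt, dark; then AcOH to pH 6; C18 (H2O/MeOH)
Reagents that add atoms: none
Why: In the Fukuyama deprotection the thiolate attacks the sulfonyl-bearing carbon of the nitroarene (SNAr through a Meisenheimer adduct) and releases SO2 and the secondary amine, while the aryl sulfate monoester anion is inert to base and soft nucleophiles and cinnamamides are poor, reversible thiol acceptors.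

**Compound list**

1 | 3,4-dihydroxybenzaldehyde | O=Cc1ccc(O)c(O)c1 | starting material
2 | 3-hydroxy-4-(methoxymethoxy)benzaldehyde | O=Cc1ccc(OCOC)c(O)c1 | intermediate
3 | methyl (E)-3-[3-hydroxy-4-(methoxymethoxy)phenyl]prop-2-enoate | COC(=O)/C=C/c1ccc(OCOC)c(O)c1 | intermediate
4 | 4-fluorobenzaldehyde | O=Cc1ccc(F)cc1 | starting material
5 | methyl (E)-3-[3-(4-formylphenoxy)-4-(methoxymethoxy)phenyl]prop-2-enoate | COC(=O)/C=C/c1ccc(OCOC)c(Oc2ccc(C=O)cc2)c1 | intermediate
6 | arylidenemalonic acid from 5, formed in the flask | COC(=O)/C=C/c1ccc(OCOC)c(Oc2ccc(C=C(C(=O)O)C(=O)O)cc2)c1 | intermediate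
7 | (E)-3-[4-[5-[(E)-3-methoxy-3-oxoprop-1-enyl]-2-(methoxymethoxy)phenoxy]phenyl]prop-2-enoic acid | COC(=O)/C=C/c1ccc(OCOC)c(Oc2ccc(/C=C/C(=O)O)cc2)c1 | intermediate
8 | 1,3-diaminopropane | NCCCN | starting material
9 | N-(3-aminopropyl)-2-nitrobenzenesulfonamide | NCCCNS(=O)(=O)c1ccccc1[N+](=O)[O-] | intermediate
10 | benzotriazol-1-yl ester of 7 (ring B terminus), formed in the flask | COC(=O)/C=C/c1ccc(OCOC)c(Oc2ccc(/C=C/C(=O)On3nnc4ccccc43)cc2)c1 | intermediate
11 | ring B N-[3-(Ns-amino)propyl] cinnamamide, ring A methyl cinnamate, O4 MOM ether | COC(=O)/C=C/c1ccc(OCOC)c(Oc2ccc(/C=C/C(=O)NCCCNS(=O)(=O)c3ccccc3[N+](=O)[O-])cc2)c1 | intermediate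
12 | ring A cinnamic acid derived from 11 | OC(=O)/C=C/c1ccc(OCOC)c(Oc2ccc(/C=C/C(=O)NCCCNS(=O)(=O)c3ccccc3[N+](=O)[O-])cc2)c1 | intermediate
13 | 4-aminobutan-1-ol | NCCCCO | starting material
14 | benzotriazol-1-yl ester of 12 (ring A terminus), formed in the flask | O=C(/C=C/c1ccc(OCOC)c(Oc2ccc(/C=C/C(=O)NCCCNS(=O)(=O)c3ccccc3[N+](=O)[O-])cc2)c1)On1nnc2ccccc21 | intermediate
15 | seco hydroxy sulfonamide: ring A N-(4-hydroxybutyl) cinnamamide, ring B N-[3-(Ns-amino)propyl] cinnamamide, O4 MOM ether | OCCCCNC(=O)/C=C/c1ccc(OCOC)c(Oc2ccc(/C=C/C(=O)NCCCNS(=O)(=O)c3ccccc3[N+](=O)[O-])cc2)c1 | intermediate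
16 | alkoxy(triphenyl)phosphonium sulfonamidate zwitterion from 15, formed in the flask | c1ccccc1[P+](c1ccccc1)(c1ccccc1)OCCCCNC(=O)/C=C/c1ccc(OCOC)c(Oc2ccc(/C=C/C(=O)NCCC[N-]S(=O)(=O)c3ccccc3[N+](=O)[O-])cc2)c1 | intermediate
17 | N4-Ns 24-membered (E,E)-macrocycle, ring A O4 MOM ether | O=C1/C=C/c2ccc(OCOC)c(c2)Oc2ccc(cc2)/C=C/C(=O)NCCCN(S(=O)(=O)c2ccccc2[N+](=O)[O-])CCCCN1 | intermediate
18 | N4-Ns (E,E)-macrocycle, free ring A C4 phenol | O=C1/C=C/c2ccc(O)c(c2)Oc2ccc(cc2)/C=C/C(=O)NCCCN(S(=O)(=O)c2ccccc2[N+](=O)[O-])CCCCN1 | intermediate
19 | N4-Ns (E,E)-macrocycle, ring A C4 hydrogen sulfate | O=C1/C=C/c2ccc(OS(=O)(=O)O)c(c2)Oc2ccc(cc2)/C=C/C(=O)NCCCN(S(=O)(=O)c2ccccc2[N+](=O)[O-])CCCCN1 | intermediate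
20 | CID124202369, (E,E)-macrocyclic spermidine bis-cinnamamide ring A C4 hydrogen sulfate | O=C1/C=C/c2ccc(OS(=O)(=O)O)c(c2)Oc2ccc(cc2)/C=C/C(=O)NCCCNCCCCN1 | target

**Step count**

Total steps: 12. Longest linear sequence: 11 steps (steps 1–4 and 6–12, from 1). Step 5 is a one-step side branch.

**Steps most likely to fail**

**Step 9.**
- Risk: ring closure may lose out to intermolecular alkylation and chain growth. The activated alcohol may also be consumed by its own neighbouring amide before the distant sulfonamide anion reaches it.
- Fallback: this separates activation from ring closure while keeping the same bond.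
  - Setting out from 15, an Appel reaction (CBr4, PPh3, CH2Cl2, 0 °C) should give the seco primary bromide F1. It is a storable electrophile that is much less prone to amide participation than a phosphonium ion.
  - Slow addition of F1 to Cs2CO3 and Bu4NI in DMF at 50–60 °C keeps the fully formed sulfonamide anion in large excess over free electrophile. This base-mediated alkylation forms the N4–CH2 bond and comes back to the route at 17.

**Step 12.**
- Risk: the thiolate may add to the cinnamamide double bonds, and sulfate may be lost during neutralisation. A zwitterion also has to be freed from salts and sulfur by-products at the very end.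
- Fallback: the thiolate step is moved ahead of sulfation, and N4 is carried through as a carbamate that a secondary amine removes.
  - Setting out from 18, PhSH and K2CO3 in DMF should give the aminophenol macrocycle F2, an ordinary extractable amine.
  - Fmoc-OSu with NaHCO3 in dioxane/water should acylate only the amine to give the N4-Fmoc phenol macrocycle F3.
  - SO3·pyridine in DMF should give the N4-Fmoc hydrogen sulfate macrocycle F4.
  - Piperidine in DMF then removes the carbamate by E1cB cleavage. The neutral fluorene by-product is washed out by trituration with ether, and the sequence comes back at 20.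

**Step 11.**
- Risk: sulfation of the phenol flanked by the aryloxy group may stall. The ionic sulfate may also hydrolyse or streak during purification.
- Fallback: sulfur is installed as a neutral, silica-stable group and unmasked afterwards.
  - Setting out from 18, [4-(acetylamino)phenyl]imidodisulfuryl difluoride and DBU in THF (or SO2F2 with Et3N) should give the aryl fluorosulfate macrocycle F5, which can be chromatographed normally.
  - Solvolysis with ethylene glycol and Cs2CO3 at rt is a known way to convert aryl fluorosulfates into aryl sulfates. It then delivers the sulfate without further chromatography and comes back at 19 (here as its cesium salt).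

**Further compounds**

F1 | step 9 | seco primary bromide: ring A N-(4-bromobutyl) cinnamamide, ring B N-[3-(Ns-amino)propyl] cinnamamide, O4 MOM ether | BrCCCCNC(=O)/C=C/c1ccc(OCOC)c(Oc2ccc(/C=C/C(=O)NCCCNS(=O)(=O)c3ccccc3[N+](=O)[O-])cc2)c1
F2 | step 12 | aminophenol macrocycle (N4–H, ring A C4 OH) | O=C1/C=C/c2ccc(O)c(c2)Oc2ccc(cc2)/C=C/C(=O)NCCCNCCCCN1
F3 | step 12 | N4-Fmoc phenol macrocycle | O=C1/C=C/c2ccc(O)c(c2)Oc2ccc(cc2)/C=C/C(=O)NCCCN(C(=O)OCC2c3ccccc3-c3ccccc32)CCCCN1
F4 | step 12 | N4-Fmoc hydrogen sulfate macrocycle | O=C1/C=C/c2ccc(OS(=O)(=O)O)c(c2)Oc2ccc(cc2)/C=C/C(=O)NCCCN(C(=O)OCC2c3ccccc3-c3ccccc32)CCCCN1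
F5 | step 11 | N4-Ns aryl fluorosulfate macrocycle | O=C1/C=C/c2ccc(OS(=O)(=O)F)c(c2)Oc2ccc(cc2)/C=C/C(=O)NCCCN(S(=O)(=O)c2ccccc2[N+](=O)[O-])CCCCN1
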